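**Plan**

1. Numbering used throughout: ring A of the target is C1 (bears the CH2OH carbon C8), C2 (H), C3 (Br), C4 (OH), C5 (OH), C6 (bears the methylene C7 that leads to ring B).
2. Retrosynthesis: C8 is traced back to an ester, and the C3–Br bond and the ring B phenol to a late bromination and demethylation. Ring A is then cut at C3–C4 and C5–C6 (retro-Diels–Alder) into a 2-carbomethoxy diene and vinylene carbonate. The diene is cut at C1–C2 (vinyl cross-coupling) and C1=C6 (olefination) back to (3-bromo-4-methoxyphenyl)acetaldehyde.
3. Enabling feature: the vicinal hydroxyl carbons C4 and C5 of ring A are a symmetric two-carbon cis-enediol unit, and C3–C2–C1–C6 is a diene that already carries C8 on C1 and the benzylic C7 (with ring B) on C6.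
4. Forward: ring B is bought. The chain is joined by one-carbon homologation, bromo-olefination and vinyl coupling. Ring A is closed by the [4+2] step and aromatised by carbonate methanolysis and double alcohol oxidation. Bromination, demethylation and ester reduction finish the route.
5. Stereochemistry: the target is achiral. The only requirement is the (2Z) geometry of the diene, which is set kinetically in the olefination and retained in the coupling. The three relative stereocentres of the cycloadduct are erased on aromatisation.

Key step: step 7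

Remark: the bromophosphonate 6 is assumed not to be a catalogue item and is made in steps 3 and 4; all chiral intermediates are racemic and drawn as one enantiomer.

**Route**

Step 1
Reactants: 1 3-bromo-4-methoxybenzaldehyde
Product: 2 2-bromo-1-methoxy-4-(2-methoxyethenyl)benzene (E/Z mixture)
Conditions: MeOCH2PPh3Cl, KOt-Bu, THF, 0 °C to rt
Reagents that add atoms: (methoxymethyl)triphenylphosphonium chloride, COC[P+](c1ccccc1)(c1ccccc1)c1ccccc1.[Cl-]
Why: Wittig olefination of the aromatic aldehyde with the methoxymethylene ylide should give the aryl enol ether as an E/Z mixture, both isomers converge on the same aldehyde in step 2, and the aryl bromide is inert to the ylide.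

Step 2
Reactants: 2 2-bromo-1-methoxy-4-(2-methoxyethenyl)benzene
Product: 3 (3-bromo-4-methoxyphenyl)acetaldehyde
Conditions: 2 M aq. HCl, THF, 50 °C
Reagents that add atoms: water, O
Why: Acid-catalysed enol ether hydrolysis (C-protonation, hydration of the oxocarbenium ion, loss of methanol) completes the one-carbon homologation; the self-condensation-prone arylacetaldehyde is to be used crude and at once.

Step 3
Reactants: 4 methyl bis(2,2,2-trifluoroethyl)phosphonoacetate
Product: 5 methyl 2,2-dibromo-2-[bis(2,2,2-trifluoroethoxy)phosphoryl]acetate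
Conditions: NaOBr (from Br2 and aq. NaOH), 0 °C
Reagents that add atoms: bromine, BrBr
Why: Hypobromite bromination of the doubly activated methylene (electrophilic halogenation of a phosphonoacetate carbanion) is driven to the gem-dibromide, because stopping at the monobromide directly would be expected to give mixtures.

Step 4
Reactants: 5 methyl 2,2-dibromo-2-[bis(2,2,2-trifluoroethoxy)phosphoryl]acetate
Product: 6 methyl 2-bromo-2-[bis(2,2,2-trifluoroethoxy)phosphoryl]acetate (racemic)
Conditions: SnCl2·2H2O, EtOH/H2O, 0 °C
Reagents that add atoms: none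
Why: SnCl2 should remove exactly one bromine by two-electron reductive dehalogenation of the activated gem-dibromide, the remaining C–Br bond being much harder to reduce; the racemic CHBr centre is destroyed in step 5.

Step 5
Reactants: 3 (3-bromo-4-methoxyphenyl)acetaldehyde; 6 methyl 2-bromo-2-[bis(2,2,2-trifluoroethoxy)phosphoryl]acetate
Product: 7 methyl (2E)-2-bromo-4-(3-bromo-4-methoxyphenyl)but-2-enoate
Conditions: KOt-Bu, 18-crown-6, THF, −78 °C; aq. NH4Cl quench at −78 °C
Reagents that add atoms: none
Why: Horner–Wadsworth–Emmons olefination with the electron-poor bis(trifluoroethyl) phosphonate under dissociating conditions (Still–Gennari-type kinetic control) should place the CH2Ar group cis to the ester, which for the bromo compound is the (E)-alkene, and −78 °C keeps enolisation of 3 in check.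

Step 6
Reactants: 7 methyl (2E)-2-bromo-4-(3-bromo-4-methoxyphenyl)but-2-enoate
Product: 8 methyl (2Z)-4-(3-bromo-4-methoxyphenyl)-2-ethenylbut-2-enoate
Conditions: Bu3SnCH=CH2, Pd2(dba)3 (cat.), AsPh3, CuI (cat.), BHT, NMP, rt to 40 °C
Reagents that add atoms: tributyl(vinyl)stannane, C=C[Sn](CCCC)(CCCC)CCCC
Why: Stille cross-coupling proceeds with retention of alkene geometry, zerovalent palladium should insert into the electron-poor alkenyl C–Br bond far faster than into the electron-rich aryl bromide, and the neutral conditions avoid base-induced migration of the skipped double bond; 8 is kept cold with BHT and used directly.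

Step 7
Reactants: 8 methyl (2Z)-4-(3-bromo-4-methoxyphenyl)-2-ethenylbut-2-enoate; 9 vinylene carbonate
Product: 10 methyl 4-(3-bromo-4-methoxybenzyl)-2-oxo-3a,4,7,7a-tetrahydro-1,3-benzodioxole-5-carboxylate (racemic all-cis endo adduct)
Conditions: 9 (10 equiv), BHT (cat.), toluene, sealed tube, 150 °C
Reagents that add atoms: none
Why: A concerted, suprafacial thermal Diels–Alder reaction between the s-cis conformer of the 2-carbomethoxy diene 8 (C3=C2–C1=C6) and the cis-enediol equivalent 9 forms C3–C4 and C5–C6 in one step; the closest known reactions are the thermal cycloadditions of vinylene carbonate to 1,3-dienes and those of 2-carbomethoxy-1,3-butadienes with unactivated or electron-rich alkenes. The six-membered carbocycle that becomes ring A is closed by an intermolecular [4+2] annulation, and the dioxolanone ring of 9 is carried in unchanged as a cis-fused ring. The C4 and C5 centres are cis because the addition is suprafacial on the cis ring alkene of 9, and the C6 centre should be cis to them because the benzyl group sits on the outside of the diene terminus and the carbonate approaches endo (Alder rule). The adduct is racemic and all three centres are erased in step 9, so the endo/exo outcome is immaterial, and no regiochemical question arises because 9 is symmetrical. The selectivity that matters is cross-cycloaddition over self-dimerisation of 8, which is secured by the large excess of 9, by the trisubstituted acrylate unit of 8 being a poor dienophile, by the radical inhibitor and by the (2Z) geometry that lets 8 reach the s-cis conformer.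

Step 8
Reactants: 10 methyl 4-(3-bromo-4-methoxybenzyl)-2-oxo-3a,4,7,7a-tetrahydro-1,3-benzodioxole-5-carboxylate
Product: 11 methyl 6-(3-bromo-4-methoxybenzyl)-4,5-dihydroxycyclohex-1-ene-1-carboxylate (racemic all-cis)
Conditions: K2CO3 (cat.), MeOH, 0 °C
Reagents that add atoms: none
Why: Base-catalysed transesterification of the strained five-membered carbonate with methanol should be fast at 0 °C, so conjugate addition or vinylogous elimination at the enoate should not compete, and no stereocentre is touched.

Step 9
Reactants: 11 methyl 6-(3-bromo-4-methoxybenzyl)-4,5-dihydroxycyclohex-1-ene-1-carboxylate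
Product: 13 methyl 2-(3-bromo-4-methoxybenzyl)-3,4-dihydroxybenzoate, via ene-dione 12 (not isolated)
Conditions: DMSO, (CF3CO)2O, CH2Cl2, −78 °C; then Et3N, −78 °C to rt
Reagents that add atoms: none
Why: Activated-DMSO oxidation (Swern type, trifluoroacetic anhydride variant) of both secondary hydroxyls avoids the glycol cleavage of metal oxidants, and the resulting cyclohex-4-ene-1,2-dione 12 is a tautomer of the catechol, to which it should enolise under Et3N with loss of all three stereocentres.

Step 10
Reactants: 13 methyl 2-(3-bromo-4-methoxybenzyl)-3,4-dihydroxybenzoate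
Product: 14 methyl 5-bromo-2-(3-bromo-4-methoxybenzyl)-3,4-dihydroxybenzoate
Conditions: Br2 (1.0 equiv), AcOH, 15 °C, dark
Reagents that add atoms: bromine, BrBr
Why: Electrophilic aromatic bromination should go to C3 of ring A, the only free position ortho to a hydroxyl and meta to the ester (as vanillin brominates at its 5-position), while C2 is ortho to the ester and ring B is a deactivated bromoanisole; one equivalent in the dark avoids radical attack at the diarylmethane CH2.

Step 11
Reactants: 14 methyl 5-bromo-2-(3-bromo-4-methoxybenzyl)-3,4-dihydroxybenzoate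
Product: 15 methyl 5-bromo-2-(3-bromo-4-hydroxybenzyl)-3,4-dihydroxybenzoate
Conditions: BBr3 (5 equiv), CH2Cl2, −78 to 0 °C; then ice-water
Reagents that add atoms: none
Why: BBr3 ether cleavage (Lewis acid complexation, then bromide attack at the methyl group) frees the ring B phenol while the methyl ester and both aryl bromides should survive at low temperature; it is placed before the reduction because BBr3 would turn a benzylic alcohol into the bromide.

Step 12
Reactants: 15 methyl 5-bromo-2-(3-bromo-4-hydroxybenzyl)-3,4-dihydroxybenzoate
Product: 17 6-bromo-3-(3-bromo-4-hydroxybenzyl)-4-(hydroxymethyl)benzene-1,2-diol, via aldehyde 16 (not isolated)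
Conditions: i-Bu2AlH (8 equiv), THF, −78 to 0 °C; aq. KNaC4H4O6 (potassium sodium tartrate) work-up
Reagents that add atoms: none
Why: Hydride reduction of the aryl ester by i-Bu2AlH through the aldehyde tolerates free phenols when excess reagent is used (they are carried as aluminium phenoxides), and a near-neutral tartrate work-up should protect the 4-hydroxybenzyl alcohol from quinone methide chemistry.

**Compound list**

1 | 3-bromo-4-methoxybenzaldehyde | COc1ccc(C=O)cc1Br | starting material
2 | 2-bromo-1-methoxy-4-(2-methoxyethenyl)benzene, E/Z mixture | COC=Cc1ccc(OC)c(Br)c1 | intermediate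
3 | (3-bromo-4-methoxyphenyl)acetaldehyde | O=CCc1ccc(OC)c(Br)c1 | intermediate
4 | methyl bis(2,2,2-trifluoroethyl)phosphonoacetate | COC(=O)CP(=O)(OCC(F)(F)F)OCC(F)(F)F | starting material
5 | methyl 2,2-dibromo-2-[bis(2,2,2-trifluoroethoxy)phosphoryl]acetate | COC(=O)C(Br)(Br)P(=O)(OCC(F)(F)F)OCC(F)(F)F | intermediate
6 | methyl 2-bromo-2-[bis(2,2,2-trifluoroethoxy)phosphoryl]acetate, racemic | COC(=O)C(Br)P(=O)(OCC(F)(F)F)OCC(F)(F)F | intermediate
7 | methyl (2E)-2-bromo-4-(3-bromo-4-methoxyphenyl)but-2-enoate (CH2Ar cis to the ester) | COC(=O)/C(Br)=C\Cc1ccc(OC)c(Br)c1 | intermediate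
8 | methyl (2Z)-4-(3-bromo-4-methoxyphenyl)-2-ethenylbut-2-enoate (CH2Ar trans to the vinyl group) | C=C/C(C(=O)OC)=C/Cc1ccc(OC)c(Br)c1 | intermediate
9 | vinylene carbonate (1,3-dioxol-2-one) | O=C1OC=CO1 | starting material
10 | methyl 4-(3-bromo-4-methoxybenzyl)-2-oxo-3a,4,7,7a-tetrahydro-1,3-benzodioxole-5-carboxylate, racemic, benzyl and both ring-fusion oxygens on one face | O=C1O[C@H]2[C@@H](Cc3ccc(OC)c(Br)c3)C(C(=O)OC)=CC[C@H]2O1 | intermediate
11 | methyl 6-(3-bromo-4-methoxybenzyl)-4,5-dihydroxycyclohex-1-ene-1-carboxylate, racemic, all-cis | O[C@H]1[C@@H](Cc2ccc(OC)c(Br)c2)C(C(=O)OC)=CC[C@H]1O | intermediate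
12 | methyl 6-(3-bromo-4-methoxybenzyl)-4,5-dioxocyclohex-1-ene-1-carboxylate, racemic (one enantiomer drawn) | O=C1[C@@H](Cc2ccc(OC)c(Br)c2)C(C(=O)OC)=CCC1=O | intermediate
13 | methyl 2-(3-bromo-4-methoxybenzyl)-3,4-dihydroxybenzoate | COC(=O)c1ccc(O)c(O)c1Cc1ccc(OC)c(Br)c1 | intermediate
14 | methyl 5-bromo-2-(3-bromo-4-methoxybenzyl)-3,4-dihydroxybenzoate | COC(=O)c1cc(Br)c(O)c(O)c1Cc1ccc(OC)c(Br)c1 | intermediate
15 | methyl 5-bromo-2-(3-bromo-4-hydroxybenzyl)-3,4-dihydroxybenzoate | COC(=O)c1cc(Br)c(O)c(O)c1Cc1ccc(O)c(Br)c1 | intermediate
16 | 5-bromo-2-(3-bromo-4-hydroxybenzyl)-3,4-dihydroxybenzaldehyde | O=Cc1cc(Br)c(O)c(O)c1Cc1ccc(O)c(Br)c1 | intermediate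
17 | 6-bromo-3-(3-bromo-4-hydroxybenzyl)-4-(hydroxymethyl)benzene-1,2-diol (achiral) | OCc1cc(Br)c(O)c(O)c1Cc1ccc(O)c(Br)c1 | target

**Step count**

Total step count: 12. Longest linear sequence: 10 steps (steps 1, 2 and 5 to 12 from 1); steps 3 and 4 are a two-step side branch that joins at step 5.

**Steps most likely to fail**

Step 7. The weak dienophile may add too slowly, so that 8 dimerises, oligomerises or isomerises before the cross-adduct forms. The fallback sets out from 8 and installs the two oxygens after ring closure instead of with the dienophile. Diene 8 is combined with maleic anhydride (toluene, 60 °C), which should react far faster than 8 with itself, to give the all-cis anhydride adduct, methyl 4-(3-bromo-4-methoxybenzyl)-1,3-dioxo-1,3,3a,4,7,7a-hexahydro-2-benzofuran-5-carboxylate F1. Mild aqueous hydrolysis (H2O, THF, rt) opens it to the diacid, 3-(3-bromo-4-methoxybenzyl)-4-(methoxycarbonyl)cyclohex-4-ene-1,2-dicarboxylic acid F2. Oxidative bis-decarboxylation with Pb(OAc)4 in pyridine (60 °C) then gives methyl 6-(3-bromo-4-methoxybenzyl)cyclohexa-1,4-diene-1-carboxylate F3. OsO4 (cat.) with N-methylmorpholine N-oxide should dihydroxylate only the isolated, electron-richer C4=C5 alkene, from the face opposite the benzyl group, to give the diastereomeric cis-diol, methyl 6-(3-bromo-4-methoxybenzyl)-4,5-dihydroxycyclohex-1-ene-1-carboxylate with both hydroxyls trans to the benzyl group F4. Under the conditions of step 9, F4 is oxidised and tautomerises, and the route is rejoined at 13.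

Step 9. The second oxidation may stall, the nascent catechol may be thiomethylated by excess activated DMSO, or an activated hydroxyl may be lost by vinylogous elimination. The fallback sets out from 11 and oxidises one hydroxyl at a time. Heating 11 with Bu2SnO (toluene, reflux, water removal) gives the stannylene acetal, methyl 4-(3-bromo-4-methoxybenzyl)-2,2-dibutyl-3a,4,7,7a-tetrahydro-1,3,2-benzodioxastannole-5-carboxylate F5. Titration with Br2 (CH2Cl2, rt) should oxidise exactly one oxygen to give the α-ketol, methyl 6-(3-bromo-4-methoxybenzyl)-5-hydroxy-4-oxocyclohex-1-ene-1-carboxylate F6; the regioisomeric ketol serves equally. Acyloin oxidation with Cu(OAc)2 in aqueous AcOH (60 °C) then gives the dione, which tautomerises, and the route is rejoined at 13.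

Step 10. Regiocontrol may be lost through attack at C2 of ring A (para to the C5 hydroxyl) or on ring B, or the catechol may be oxidised to the quinone. The fallback sets out from 13 and masks the competing hydroxyl. Acetic anhydride in pyridine gives the diacetate, methyl 3,4-diacetoxy-2-(3-bromo-4-methoxybenzyl)benzoate F7. One equivalent of pyrrolidine (CH2Cl2, 0 °C) should remove the more activated acetate para to the ester to give methyl 3-acetoxy-2-(3-bromo-4-methoxybenzyl)-4-hydroxybenzoate F8, in which only the C4 hydroxyl activates and C3 is its single free ortho position. Bromination (Br2, AcOH) then gives methyl 3-acetoxy-5-bromo-2-(3-bromo-4-methoxybenzyl)-4-hydroxybenzoate F9, and K2CO3 in MeOH removes the remaining acetate, rejoining the route at 14.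

**Further compounds**

F1 | step 7 | methyl 4-(3-bromo-4-methoxybenzyl)-1,3-dioxo-1,3,3a,4,7,7a-hexahydro-2-benzofuran-5-carboxylate, racemic, all-cis | O=C1OC(=O)[C@H]2[C@@H](Cc3ccc(OC)c(Br)c3)C(C(=O)OC)=CC[C@H]21
F2 | step 7 | 3-(3-bromo-4-methoxybenzyl)-4-(methoxycarbonyl)cyclohex-4-ene-1,2-dicarboxylic acid, racemic, all-cis | OC(=O)[C@H]1[C@@H](Cc2ccc(OC)c(Br)c2)C(C(=O)OC)=CC[C@H]1C(O)=O
F3 | step 7 | methyl 6-(3-bromo-4-methoxybenzyl)cyclohexa-1,4-diene-1-carboxylate, racemic (one enantiomer drawn) | C1=C[C@@H](Cc2ccc(OC)c(Br)c2)C(C(=O)OC)=CC1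
F4 | step 7 | methyl 6-(3-bromo-4-methoxybenzyl)-4,5-dihydroxycyclohex-1-ene-1-carboxylate, racemic, cis-diol trans to the benzyl group | O[C@@H]1[C@@H](Cc2ccc(OC)c(Br)c2)C(C(=O)OC)=CC[C@@H]1O
F5 | step 9 | methyl 4-(3-bromo-4-methoxybenzyl)-2,2-dibutyl-3a,4,7,7a-tetrahydro-1,3,2-benzodioxastannole-5-carboxylate, racemic, all-cis | CCCC[Sn]1(CCCC)O[C@H]2[C@@H](Cc3ccc(OC)c(Br)c3)C(C(=O)OC)=CC[C@H]2O1
F6 | step 9 | methyl 6-(3-bromo-4-methoxybenzyl)-5-hydroxy-4-oxocyclohex-1-ene-1-carboxylate, racemic, hydroxyl cis to the benzyl group | O[C@H]1[C@@H](Cc2ccc(OC)c(Br)c2)C(C(=O)OC)=CCC1=O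
F7 | step 10 | methyl 3,4-diacetoxy-2-(3-bromo-4-methoxybenzyl)benzoate | COC(=O)c1ccc(OC(C)=O)c(OC(C)=O)c1Cc1ccc(OC)c(Br)c1
F8 | step 10 | methyl 3-acetoxy-2-(3-bromo-4-methoxybenzyl)-4-hydroxybenzoate | COC(=O)c1ccc(O)c(OC(C)=O)c1Cc1ccc(OC)c(Br)c1
F9 | step 10 | methyl 3-acetoxy-5-bromo-2-(3-bromo-4-methoxybenzyl)-4-hydroxybenzoate | COC(=O)c1cc(Br)c(O)c(OC(C)=O)c1Cc1ccc(OC)c(Br)c1
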